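Assumption: the target SMILES has no stereocentre and no stereogenic double bond. IN1159 is achiral, so the "single enantiomer" requirement sets no stereochemical task.

**Retrosynthetic overview**
1. Target ⇒ 2-hydroxy-4-methoxy-6-phenethyl-benzophenone bis(benzyl ether). One hydrogenolysis removes both benzyl groups and turns Ar–C(=O)–Ar into Ar–CH2–Ar, so the carbonyl is a traceless activating and directing group.
2. Key step: the central resorcinol ring is built de novo by a Diels–Alder benzannulation of Brassard's diene with an aryl alkynyl ketone. It is the only ring formed; both outer rings are bought.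
3. Ynone ⇒ acyl Sonogashira coupling of 4-(benzyloxy)benzoyl chloride with a 4-aryl-1-butyne. The butyne ⇒ 3-(benzyloxy)benzyl bromide + lithiated 1-(trimethylsilyl)propyne.
4. Diene ⇒ methyl acetoacetate, by enol etherification and then γ-deprotonation with O-silylation.
5. Avoided first choice: Wittig/hydrogenation to the bibenzyl, then Friedel–Crafts benzylation of the finished resorcinol, which has a C2/C4/C6 regiochemistry problem.

**Route**

Step 1
Reactants: 1 methyl acetoacetate
Product: 3 methyl (E)-3-methoxybut-2-enoate, via dimethyl ketal 2 (not isolated)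
Conditions: HC(OMe)3 (1.1 equiv), cat. H2SO4, MeOH, rt; neutralise, distil
Reagents that add atoms: trimethyl orthoformate, COC(OC)OC
Why: Acid-catalysed orthoester ketalisation followed by loss of MeOH on distillation (enol ether formation) gives the conjugated, thermodynamically preferred E enol ether.

Step 2
Reactants: 3 methyl (E)-3-methoxybut-2-enoate
Product: 5 1,3-dimethoxy-1-(trimethylsilyloxy)buta-1,3-diene (Brassard's diene), via lithium dienolate 4 (not isolated)
Conditions: LDA (commercial solution, 1.1 equiv), THF, −78 °C; TMSCl (1.3 equiv), −78 °C to rt; pentane filtration, Kugelrohr distillation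
Reagents that add atoms: chlorotrimethylsilane, C[Si](C)(C)Cl
Why: Kinetic γ-deprotonation of the vinylogous carbonate and O-silylation of the extended enolate by the hard silyl chloride (silyl ketene acetal formation) give the diene, whose C1=C2 geometry is lost later on aromatisation.

Step 3
Reactants: 6 1-(trimethylsilyl)propyne; 7 3-(benzyloxy)benzyl bromide
Product: 10 1-(benzyloxy)-3-(but-3-yn-1-yl)benzene, via lithiated silylpropyne 8 (not isolated), via silyl alkyne 9 (not isolated)
Conditions: 6 (1.2 equiv), n-BuLi, THF, −78 °C; 7, −78 °C to rt; then MeOH, K2CO3 (0.3 equiv), rt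
Reagents that add atoms: none
Why: SN2 alkylation of the silyl-stabilised propargyl-lithium occurs at the propargylic carbon because the silyl group suppresses the allenyl mode, and methoxide-catalysed protodesilylation then frees the terminal alkyne without touching the benzyl ether.

Step 4
Reactants: 10 1-(benzyloxy)-3-(but-3-yn-1-yl)benzene; 11 4-(benzyloxy)benzoyl chloride
Product: 12 1-[4-(benzyloxy)phenyl]-5-[3-(benzyloxy)phenyl]pent-2-yn-1-one
Conditions: PdCl2(PPh3)2 (2 mol %), CuI (4 mol %), Et3N (1.1 equiv), THF, rt
Reagents that add atoms: none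
Why: Acyl Sonogashira coupling (oxidative addition of the aroyl chloride, copper acetylide transmetalation, reductive elimination) gives the ynone in one step at rt, and only one equivalent of base is used so that the product does not isomerise.

Step 5
Reactants: 12 1-[4-(benzyloxy)phenyl]-5-[3-(benzyloxy)phenyl]pent-2-yn-1-one; 5 Brassard's diene
Product: 15 [4-(benzyloxy)phenyl]{2-[2-(3-(benzyloxy)phenyl)ethyl]-6-hydroxy-4-methoxyphenyl}methanone, via cycloadduct 13 (not isolated), via aryl silyl ether 14 (not isolated)
Conditions: 5 (3 equiv), PhMe, 120 °C, sealed tube, 36 h; then 1 M HCl, THF, rt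
Reagents that add atoms: none
Why: In this regioselective normal-demand Diels–Alder benzannulation the nucleophilic C4 of the vinylogous ketene acetal bonds to the electrophilic β-alkynyl carbon and C1 to the acyl-bearing carbon, after which loss of MeOH and desilylation aromatise the adduct so that OH ends up ortho and OMe para to the aroyl group and no stereocentre survives.

Step 6
Reactants: 15 [4-(benzyloxy)phenyl]{2-[2-(3-(benzyloxy)phenyl)ethyl]-6-hydroxy-4-methoxyphenyl}methanone
Product: 18 2-(4-hydroxybenzyl)-3-[2-(3-hydroxyphenyl)ethyl]-5-methoxyphenol (IN1159), via triphenol ketone 16 (not isolated), via benzhydrol 17 (not isolated)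
Conditions: H2 (5 bar), 10% Pd/C, EtOH–AcOH (10:1), 50 °C
Reagents that add atoms: none
Why: Catalytic hydrogenolysis over Pd/C cleaves both benzyl ethers, reduces the aryl ketone and hydrogenolyses the doubly donor-activated benzhydrol C–O bond (the same reaction type that converts acylresorcinols into alkylresorcinols), and the transient carbinol centre of 17 is erased to leave the achiral target.

**Compound list**
1 | methyl acetoacetate | CC(=O)CC(=O)OC | starting material
2 | methyl 3,3-dimethoxybutanoate | COC(C)(OC)CC(=O)OC | intermediate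
3 | methyl (E)-3-methoxybut-2-enoate | CO/C(C)=C/C(=O)OC | intermediate
4 | lithium 1,3-dimethoxybuta-1,3-dien-1-olate | C=C(OC)C=C(OC)[O-].[Li+] | intermediate
5 | 1,3-dimethoxy-1-(trimethylsilyloxy)buta-1,3-diene (Brassard's diene; C1=C2 geometry not relevant) | C=C(OC)C=C(OC)O[Si](C)(C)C | intermediate
6 | 1-(trimethylsilyl)propyne | CC#C[Si](C)(C)C | starting material
7 | 3-(benzyloxy)benzyl bromide | BrCc1cccc(OCc2ccccc2)c1 | starting material
8 | 3-lithio-1-(trimethylsilyl)propyne | [Li]CC#C[Si](C)(C)C | intermediate
9 | {4-[3-(benzyloxy)phenyl]but-1-yn-1-yl}trimethylsilane | C[Si](C)(C)C#CCCc1cccc(OCc2ccccc2)c1 | intermediate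
10 | 1-(benzyloxy)-3-(but-3-yn-1-yl)benzene | C#CCCc1cccc(OCc2ccccc2)c1 | intermediate
11 | 4-(benzyloxy)benzoyl chloride | O=C(Cl)c1ccc(OCc2ccccc2)cc1 | starting material
12 | 1-[4-(benzyloxy)phenyl]-5-[3-(benzyloxy)phenyl]pent-2-yn-1-one | O=C(C#CCCc1cccc(OCc2ccccc2)c1)c1ccc(OCc2ccccc2)cc1 | intermediate
13 | cyclohexa-1,4-diene Diels–Alder adduct (racemic, transient) | COC1=CC(OC)(O[Si](C)(C)C)C(C(=O)c2ccc(OCc3ccccc3)cc2)=C(CCc2cccc(OCc3ccccc3)c2)C1 | intermediate
14 | trimethylsilyl ether of 15 | COc1cc(O[Si](C)(C)C)c(C(=O)c2ccc(OCc3ccccc3)cc2)c(CCc2cccc(OCc3ccccc3)c2)c1 | intermediate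
15 | [4-(benzyloxy)phenyl]{2-[2-(3-(benzyloxy)phenyl)ethyl]-6-hydroxy-4-methoxyphenyl}methanone | COc1cc(O)c(C(=O)c2ccc(OCc3ccccc3)cc2)c(CCc2cccc(OCc3ccccc3)c2)c1 | intermediate
16 | {2-hydroxy-6-[2-(3-hydroxyphenyl)ethyl]-4-methoxyphenyl}(4-hydroxyphenyl)methanone | COc1cc(O)c(C(=O)c2ccc(O)cc2)c(CCc2cccc(O)c2)c1 | intermediate
17 | 2-[hydroxy(4-hydroxyphenyl)methyl]-3-[2-(3-hydroxyphenyl)ethyl]-5-methoxyphenol (racemic, transient) | COc1cc(O)c(C(O)c2ccc(O)cc2)c(CCc2cccc(O)c2)c1 | intermediate
18 | 2-(4-hydroxybenzyl)-3-[2-(3-hydroxyphenyl)ethyl]-5-methoxyphenol (IN1159, achiral) | COc1cc(O)c(Cc2ccc(O)cc2)c(CCc2cccc(O)c2)c1 | target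

**Step count**
- Total steps: 6.
- Longest linear sequence: 4 (steps 3, 4, 5, 6, or equally steps 1, 2, 5, 6).

**Three steps most likely to fail**

Step 5 (key benzannulation).
- Risks:
  - The ynone carries a β-alkyl group and a donor-substituted aryl group, so it is a sluggish dienophile.
  - The diene can decompose, for example by silyl migration, before it reacts.
  - A stepwise Michael/aldol course, or loss of silanol instead of methanol, would give other arenes.
- Fallback: it sets out from 7 and comes back at 15, and it gives up ring construction altogether. Commercial methyl 2-hydroxy-4-methoxy-6-methylbenzoate is doubly deprotonated with LDA (2.5 equiv, THF, −78 °C). Its lateral benzylic carbanion is alkylated with 7 to give methyl 2-[2-(3-(benzyloxy)phenyl)ethyl]-6-hydroxy-4-methoxybenzoate F1. Commercial 1-(benzyloxy)-4-bromobenzene and n-BuLi give 4-(benzyloxy)phenyllithium F2, which is added in excess (3 equiv, THF, −78 to 0 °C) to the ester. The ortho phenoxide and the two ortho substituents of the resulting ketone block a second addition, so work-up gives 15.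

Step 6 (ketone to methylene during debenzylation).
- Risks:
  - The chelated, di-ortho-substituted, donor-deactivated ketone may stop at 16 or 17.
  - Under acid, the cation derived from 17 could be trapped by the pendant 3-hydroxyphenyl ring in a seven-membered Friedel–Crafts closure.
- Fallback: it sets out from 15 and comes back at 18, and it replaces surface hydrogenolysis by basic hydride/quinone methide chemistry. Compound 15 is treated with ethyl chloroformate and Et3N (THF, 0 °C) to give 2-[4-(benzyloxy)benzoyl]-3-[2-(3-(benzyloxy)phenyl)ethyl]-5-methoxyphenyl ethyl carbonate F3. NaBH4 in THF–water reduces the now unchelated ketone. The alkoxide takes over the carbonate group, and ethyl carbonate is expelled to give the transient ortho-quinone methide F4. A second hydride reduces this at once to 2-[4-(benzyloxy)benzyl]-3-[2-(3-(benzyloxy)phenyl)ethyl]-5-methoxyphenol F5. Neutral hydrogenolysis (H2 1 bar, Pd/C, EtOAc, rt) then removes the two benzyl groups to give 18.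

Step 4 (acyl Sonogashira).
- Risks:
  - The amine can isomerise the ynone through its propargylic CH2 to an allenyl ketone.
  - Amine or chloride can add in conjugate fashion to the ynone.
  - Glaser dimerisation of 10 competes.
- Fallback: it sets out from 10 and comes back at 12, and it uses 1,2-addition and oxidation instead of cross-coupling. Compound 10 is deprotonated with n-BuLi (THF, −78 °C) and added to commercial 4-(benzyloxy)benzaldehyde to give racemic 1-[4-(benzyloxy)phenyl]-5-[3-(benzyloxy)phenyl]pent-2-yn-1-ol F6. Activated MnO2 (CH2Cl2, rt) oxidises this alcohol to 12 under neutral conditions.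

**Further compounds**
F1 | step 5 | methyl 2-[2-(3-(benzyloxy)phenyl)ethyl]-6-hydroxy-4-methoxybenzoate | COC(=O)c1c(O)cc(OC)cc1CCc1cccc(OCc2ccccc2)c1
F2 | step 5 | 4-(benzyloxy)phenyllithium | [Li]c1ccc(OCc2ccccc2)cc1
F3 | step 6 | 2-[4-(benzyloxy)benzoyl]-3-[2-(3-(benzyloxy)phenyl)ethyl]-5-methoxyphenyl ethyl carbonate | CCOC(=O)Oc1cc(OC)cc(CCc2cccc(OCc3ccccc3)c2)c1C(=O)c1ccc(OCc2ccccc2)cc1
F4 | step 6 | ortho-quinone methide (transient) | O=C1C=C(OC)C=C(CCc2cccc(OCc3ccccc3)c2)C1=Cc1ccc(OCc2ccccc2)cc1
F5 | step 6 | 2-[4-(benzyloxy)benzyl]-3-[2-(3-(benzyloxy)phenyl)ethyl]-5-methoxyphenol | COc1cc(O)c(Cc2ccc(OCc3ccccc3)cc2)c(CCc2cccc(OCc3ccccc3)c2)c1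
F6 | step 4 | 1-[4-(benzyloxy)phenyl]-5-[3-(benzyloxy)phenyl]pent-2-yn-1-ol (racemic) | OC(C#CCCc1cccc(OCc2ccccc2)c1)c1ccc(OCc2ccccc2)cc1
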